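**Retrosynthetic overview**

1. The target ⇐ 3‑methoxy‑5‑alkylphenol carrying the side‑chain acetate: the C1 carbonyl oxygen (quinone numbering, C1 lies between C2–OMe and C6–side chain) is added last by para‑oxidation.
2. That phenol ⇐ a 6‑alkyl‑4‑methoxysalicylate ⇐ a 6‑alkyl‑2,4‑dioxocyclohexane‑1‑carboxylate: oxidative aromatisation with O‑methylation at the C2 oxygen, then loss of the ester carbon from C5 as CO2.
3. Key disconnection, which forms the only ring of the target: the dioxocyclohexanecarboxylate ⇐ an (E)‑alk‑3‑en‑2‑one + dimethyl malonate, a Michael/Claisen [4+2] annulation that makes C5–C6 and C3–C4.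
4. Enabling feature: on the six‑membered ring the C2 oxygen, the C4 oxygen and the C6 side chain are mutually meta and C3 and C5 carry only H. C5–C4 is therefore an acetate (malonate) unit and C6–C1–C2–C3 is the β‑carbon, α‑carbon, carbonyl and methyl of a methyl enone, as in a polyketide alkylresorcinol.
5. The enone ⇐ a homoallylic benzyl ether + methyl vinyl ketone (cross‑metathesis); the stereocentre comes from (R)‑epichlorohydrin by two copper‑catalysed Grignard openings.

Key step: step 5

Remark: ring atoms in the Why lines carry the quinone numbering given above; 12 is drawn as its triketo tautomer, although it should exist mainly as an enol and as a mixture of ring diastereomers, which is of no consequence because these ring centres become sp2 in step 6.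

**Route**

Step 1
Reactants: 1 (R)‑epichlorohydrin; 2 dodecylmagnesium bromide
Product: 4 (2R)‑2‑tridecyloxirane, via chlorohydrin 3 (not isolated)
Conditions: 2 (1.15 equiv), copper iodide CuI (5 mol %), THF, −40 → 0 °C; then 3 M aq NaOH, rt
Reagents that add atoms: none
Why: Copper‑catalysed Grignard opening (SN2) takes place at the unsubstituted epoxide carbon faster than displacement of chloride, and hydroxide then closes the chlorohydrin by intramolecular Williamson etherification onto CH2Cl; the C–O bond at the stereocentre is never broken, so the (R) configuration of 1 is carried unchanged into 4.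

Step 2
Reactants: 4 (2R)‑2‑tridecyloxirane; 5 vinylmagnesium bromide
Product: 6 (4R)‑heptadec‑1‑en‑4‑ol
Conditions: 5 (1.5 equiv), CuI (10 mol %), THF, −30 → 0 °C; cold 1 M HCl work‑up
Reagents that add atoms: none
Why: Copper‑catalysed SN2 opening of a terminal epoxide by the vinyl Grignard reagent occurs at the CH2 carbon, so the carbinol stereocentre is retained as (R).

Step 3
Reactants: 6 (4R)‑heptadec‑1‑en‑4‑ol
Product: 7 (4R)‑4‑(benzyloxy)heptadec‑1‑ene
Conditions: NaH (1.5 equiv), BnBr (1.3 equiv), Bu4NI (cat.), THF/DMF, 0 °C → rt
Reagents that add atoms: benzyl bromide, BrCc1ccccc1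
Why: Williamson etherification of the sodium alkoxide with benzyl bromide (iodide catalysis) gives an ether that should withstand methoxide, hot alkali, hot dilute acid and HI in methanol in steps 5 to 7; the stereocentre is not involved.

Step 4
Reactants: 7 (4R)‑4‑(benzyloxy)heptadec‑1‑ene; 8 methyl vinyl ketone
Product: 9 (3E,6R)‑6‑(benzyloxy)nonadec‑3‑en‑2‑one
Conditions: 8 (3 equiv), second‑generation Hoveyda–Grubbs catalyst RuCl2(H2IMes)(=CH‑C6H4‑2‑OiPr) (3 mol %), CH2Cl2, 40 °C
Reagents that add atoms: none
Why: Olefin cross‑metathesis of a terminal alkene with an electron‑poor enone that hardly homodimerises is selective for the cross product and gives the E‑enone under thermodynamic control; the homoallylic stereocentre is untouched.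

Step 5
Reactants: 9 (3E,6R)‑6‑(benzyloxy)nonadec‑3‑en‑2‑one; 10 dimethyl malonate
Product: 12 methyl 6‑[(2R)‑2‑(benzyloxy)pentadecyl]‑2,4‑dioxocyclohexane‑1‑carboxylate, via Michael adduct 11 (not isolated)
Conditions: 10 (1.2 equiv), NaOMe (1.1 equiv), MeOH, 0 °C → rt, then reflux; cold 1 M HCl work‑up
Reagents that add atoms: none
Why: Sodiomalonate adds 1,4 to the enone (bond C5–C6), proton transfer gives the methyl‑ketone enolate, and this attacks one malonate ester carbonyl and expels methoxide (bond C3–C4), after which the ring is held as its doubly stabilised enolate, which pulls the reversible sequence to the product. The closest known reaction type is the Michael–Claisen (Michael–Dieckmann) synthesis of 6‑alkyl‑2,4‑dioxocyclohexane‑1‑carboxylates from alk‑3‑en‑2‑ones and malonates, the standard entry to 5‑alkylresorcinols, and the ring so made carries the acetate‑derived oxygen pattern of a polyketide alkylresorcinol. The ring closes in a 6‑exo‑trig Claisen condensation, and of the two ketone enolates only the methyl one can reach an ester through a six‑membered transition state. The two new ring stereocentres (C5 and C6) form without control and need none, since both become sp2 in step 6, and the side‑chain stereocentre is neither acidic nor next to a reacting centre. The step needs 1,4‑ over 1,2‑addition, C‑ over O‑acylation and no loss of benzyl oxide from the γ‑deprotonated enone: the soft malonate anion and thermodynamic control should secure the first two, and running the conjugate addition at 0 °C to room temperature in malonate‑buffered methoxide, so that no enone is left when the mixture is heated, should secure the third.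

Step 6
Reactants: 12 methyl 6‑[(2R)‑2‑(benzyloxy)pentadecyl]‑2,4‑dioxocyclohexane‑1‑carboxylate
Product: 14 methyl 2‑[(2R)‑2‑(benzyloxy)pentadecyl]‑6‑hydroxy‑4‑methoxybenzoate, via enol ether 13 (not isolated)
Conditions: I2 (1.5 equiv), MeOH, reflux; aq Na2S2O3 work‑up
Reagents that add atoms: methanol, CO
Why: Iodine–methanol oxidative aromatisation of a cyclohexenone: HI formed in the flask catalyses conversion of the ketone at C2 into its methyl enol ether 13, α‑iodination and loss of HI then give the arene, while the oxygen at C4 should stay a free hydroxyl because it is held as the ester‑chelated enol; no stereocentre is formed and the two ring stereocentres of 12 vanish.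

Step 7
Reactants: 14 methyl 2‑[(2R)‑2‑(benzyloxy)pentadecyl]‑6‑hydroxy‑4‑methoxybenzoate
Product: 16 3‑[(2R)‑2‑(benzyloxy)pentadecyl]‑5‑methoxyphenol, via salicylic acid 15 (not isolated)
Conditions: NaOH, dioxane/H2O, reflux; then 2 M HCl to pH 1, 80 °C
Reagents that add atoms: none
Why: Saponification of the hindered salicylate followed by ipso‑protonation and loss of CO2 from the ortho,para‑dioxygenated benzoic acid 15 (decarboxylation of a β‑resorcylic‑type acid) removes the activating ester carbon from C5; the benzyl ether and the stereocentre should be inert to both stages.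

Step 8
Reactants: 16 3‑[(2R)‑2‑(benzyloxy)pentadecyl]‑5‑methoxyphenol
Product: 17 3‑[(2R)‑2‑hydroxypentadecyl]‑5‑methoxyphenol
Conditions: H2 (1 atm), Pd/C (10% palladium on carbon), EtOAc/EtOH, rt
Reagents that add atoms: none
Why: Hydrogenolysis cleaves the benzylic C–O bond only, so the alkyl C–O bond at the stereocentre and its (R) configuration remain, and the electron‑rich arene is not reduced under these conditions.

Step 9
Reactants: 17 3‑[(2R)‑2‑hydroxypentadecyl]‑5‑methoxyphenol
Product: 19 (2R)‑1‑(3‑hydroxy‑5‑methoxyphenyl)pentadecan‑2‑yl acetate, via diacetate 18 (not isolated)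
Conditions: Ac2O (2.5 equiv), pyridine, DMAP (cat.), CH2Cl2, rt; then pyrrolidine (3 equiv), 0 °C → rt
Reagents that add atoms: acetic anhydride, CC(=O)OC(C)=O
Why: Exhaustive acetylation followed by chemoselective aminolysis: an aryl acetate, with phenoxide as leaving group, is cleaved by pyrrolidine far faster than a secondary alkyl acetate, which leaves the side‑chain ester in place.

Step 10
Reactants: 19 (2R)‑1‑(3‑hydroxy‑5‑methoxyphenyl)pentadecan‑2‑yl acetate
Product: 20 (2R)‑1‑(5‑methoxy‑3,6‑dioxocyclohexa‑1,4‑dien‑1‑yl)pentadecan‑2‑yl acetate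
Conditions: Fremy's salt (KSO3)2NO (2.5 equiv), KH2PO4 buffer (pH 6), acetone/H2O, 0 °C → rt
Reagents that add atoms: potassium nitrosodisulfonate (Fremy's salt), [K+].[K+].[O]N(S(=O)(=O)[O-])S(=O)(=O)[O-]
Why: Teuber oxidation: the first nitrosodisulfonate radical takes the phenolic hydrogen, the second couples at the free para carbon (C1, between the methoxy group and the side chain) and loss of imidodisulfonate gives the para‑quinone, the buffered medium leaving the acetate and the stereocentre untouched.

**Compound list**

1 | (R)‑epichlorohydrin, (2R)‑2‑(chloromethyl)oxirane | ClC[C@H]1CO1 | starting material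
2 | dodecylmagnesium bromide | CCCCCCCCCCCC[Mg]Br | starting material
3 | (2R)‑1‑chloropentadecan‑2‑ol | CCCCCCCCCCCCC[C@H](CCl)O | intermediate
4 | (2R)‑2‑tridecyloxirane | CCCCCCCCCCCCC[C@@H]1CO1 | intermediate
5 | vinylmagnesium bromide | C=C[Mg]Br | starting material
6 | (4R)‑heptadec‑1‑en‑4‑ol | CCCCCCCCCCCCC[C@H](CC=C)O | intermediate
7 | (4R)‑4‑(benzyloxy)heptadec‑1‑ene | CCCCCCCCCCCCC[C@H](CC=C)OCc1ccccc1 | intermediate
8 | methyl vinyl ketone (but‑3‑en‑2‑one) | CC(=O)C=C | starting material
9 | (3E,6R)‑6‑(benzyloxy)nonadec‑3‑en‑2‑one | CCCCCCCCCCCCC[C@H](C/C=C/C(C)=O)OCc1ccccc1 | intermediate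
10 | dimethyl malonate | COC(=O)CC(=O)OC | starting material
11 | dimethyl 2‑[(6R)‑6‑(benzyloxy)‑2‑oxononadecan‑4‑yl]propanedioate (Michael adduct, both C4 epimers) | CCCCCCCCCCCCC[C@H](CC(CC(C)=O)C(C(=O)OC)C(=O)OC)OCc1ccccc1 | intermediate
12 | methyl 6‑[(2R)‑2‑(benzyloxy)pentadecyl]‑2,4‑dioxocyclohexane‑1‑carboxylate (ring diastereomers, enolised) | CCCCCCCCCCCCC[C@H](CC1CC(=O)CC(=O)C1C(=O)OC)OCc1ccccc1 | intermediate
13 | methyl 6‑[(2R)‑2‑(benzyloxy)pentadecyl]‑4‑methoxy‑2‑oxocyclohex‑3‑ene‑1‑carboxylate | CCCCCCCCCCCCC[C@H](CC1CC(OC)=CC(=O)C1C(=O)OC)OCc1ccccc1 | intermediate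
14 | methyl 2‑[(2R)‑2‑(benzyloxy)pentadecyl]‑6‑hydroxy‑4‑methoxybenzoate | CCCCCCCCCCCCC[C@H](Cc1cc(OC)cc(O)c1C(=O)OC)OCc1ccccc1 | intermediate
15 | 2‑[(2R)‑2‑(benzyloxy)pentadecyl]‑6‑hydroxy‑4‑methoxybenzoic acid | CCCCCCCCCCCCC[C@H](Cc1cc(OC)cc(O)c1C(=O)O)OCc1ccccc1 | intermediate
16 | 3‑[(2R)‑2‑(benzyloxy)pentadecyl]‑5‑methoxyphenol | CCCCCCCCCCCCC[C@H](Cc1cc(O)cc(OC)c1)OCc1ccccc1 | intermediate
17 | 3‑[(2R)‑2‑hydroxypentadecyl]‑5‑methoxyphenol | CCCCCCCCCCCCC[C@H](Cc1cc(O)cc(OC)c1)O | intermediate
18 | (2R)‑1‑(3‑acetoxy‑5‑methoxyphenyl)pentadecan‑2‑yl acetate | CCCCCCCCCCCCC[C@H](Cc1cc(OC(C)=O)cc(OC)c1)OC(C)=O | intermediate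
19 | (2R)‑1‑(3‑hydroxy‑5‑methoxyphenyl)pentadecan‑2‑yl acetate | CCCCCCCCCCCCC[C@H](Cc1cc(O)cc(OC)c1)OC(C)=O | intermediate
20 | (2R)‑1‑(5‑methoxy‑3,6‑dioxocyclohexa‑1,4‑dien‑1‑yl)pentadecan‑2‑yl acetate | CCCCCCCCCCCCC[C@H](CC1=CC(=O)C=C(OC)C1=O)OC(C)=O | target

**Step count and risks**

Total step count: 10. Longest linear sequence: 10 steps (1 → 20).

The three steps most likely to fail:

Step 6. The enol ether may form at both ring oxygens (over‑methylation), the very electron‑rich product ring may be iodinated, or dehydrogenation may stall at the enol ether stage. The fallback sets out from 12 and comes back to the route at 14. It separates aromatisation from O‑methylation and relies on chelation instead of kinetic enol‑ether selectivity. Dehydrogenation of 12 with DDQ (dioxane, reflux) should give methyl 2‑[(2R)‑2‑(benzyloxy)pentadecyl]‑4,6‑dihydroxybenzoate F1. Because the hydroxyl ortho to the ester is chelated, MeI (1.05 equiv)/K2CO3 in acetone should methylate only the para hydroxyl and give 14.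

Step 5. The enone may be deprotonated at its γ‑carbon and lose benzyl oxide (vinylogous β‑elimination) before conjugate addition, the Michael addition may revert on heating, or acylation may occur on oxygen instead of carbon. The fallback sets out from 4 and comes back to the route at 17. It gives up the ring construction and takes the ring from a ready‑made arene. Copper‑catalysed opening of epoxide 4 with commercial 3,5‑dimethoxyphenylmagnesium chloride (CuI cat., THF, −30 → 0 °C) should give (2R)‑1‑(3,5‑dimethoxyphenyl)pentadecan‑2‑ol F2. NaSEt in DMF at 140 °C should then cleave one methyl ether only, since the phenoxide formed shuts down the second cleavage, and give 17.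

Step 10. The second radical may couple at an ortho carbon instead of the hindered para carbon (ortho‑quinone formation), or the very lipophilic phenol may react so slowly in the aqueous medium that the reagent decays first. The fallback sets out from 19 and comes back to the route at 20. It replaces the radical oxidation by a two‑electron dearomatisation with a hypervalent iodine reagent. PhI(OAc)2 (2.2 equiv) in MeOH at 0 °C should give the para‑quinone monoketal (2R)‑1‑(5,6,6‑trimethoxy‑3‑oxocyclohexa‑1,4‑dien‑1‑yl)pentadecan‑2‑yl acetate F3. Dilute aqueous oxalic acid in THF should then hydrolyse the ketal to 20 without touching the acetate.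

**Further compounds**

F1 | step 6 | methyl 2‑[(2R)‑2‑(benzyloxy)pentadecyl]‑4,6‑dihydroxybenzoate | CCCCCCCCCCCCC[C@H](Cc1cc(O)cc(O)c1C(=O)OC)OCc1ccccc1
F2 | step 5 | (2R)‑1‑(3,5‑dimethoxyphenyl)pentadecan‑2‑ol | CCCCCCCCCCCCC[C@H](Cc1cc(OC)cc(OC)c1)O
F3 | step 10 | (2R)‑1‑(5,6,6‑trimethoxy‑3‑oxocyclohexa‑1,4‑dien‑1‑yl)pentadecan‑2‑yl acetate | CCCCCCCCCCCCC[C@H](CC1=CC(=O)C=C(OC)C1(OC)OC)OC(C)=O
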